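**Strategy.** Everything hinges on the C6–C1′ bond between the two rings. C6 is the quaternary ether carbon of oxane ring A (O1–C2Me2–C3HBr–C4–C5–C6), and C1′ of cyclohexane ring B is a stereocentre solely because the C4′(Me)(Cl)–C5′(Br) edge makes the two arms of ring B unlike. One catalytic oxo-Diels–Alder reaction of 1-methylcyclohexa-1,3-diene with a homoprenyl 2-oxo ester forges this bond and an expendable C4′–O bridge, setting C6 and C1′ together inside a 2-oxabicyclo[2.2.2]octene. Opening the bridge unveils the (R,R)-enantiomer of α-bisabolol, which is then carried to ring A and the ring B halides.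

Key step: step 4

Locants used for all intermediates: ring A is O1, C2 (CMe2), C3, C4, C5, C6; ring B is C1′ (bonded to C6), C2′, C3′, C4′ (methyl-bearing), C5′, C6′.

Assumption: the facial sense of the copper catalyst follows the square-planar chelate model for 2-oxo esters, in which the (S,S)-ligand exposes the si face of the ketone; the (R,R)-ligand is therefore specified, and the mirror-image ligand would be used if the sense proved reversed.

**Route**

Step 1
Reactants: 1 3-methylcyclohex-2-en-1-one
Product: 2 4-methyl-N′-(3-methylcyclohex-2-en-1-ylidene)benzenesulfonohydrazide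
Conditions: TsNHNH2 (1.05 equiv), EtOH, cat. HCl, rt
Reagents that add atoms: 4-methylbenzenesulfonohydrazide, Cc1ccc(cc1)S(=O)(=O)NN
Why: Acid-catalysed hydrazone formation at the enone carbonyl is fast, leaves the conjugated alkene untouched and creates no stereocentre.

Step 2
Reactants: 2 4-methyl-N′-(3-methylcyclohex-2-en-1-ylidene)benzenesulfonohydrazide
Product: 4 1-methylcyclohexa-1,3-diene, via vinyllithium 3 (not isolated)
Conditions: MeLi (2.2 equiv), Et2O, 0 °C to rt; then H2O; distillation
Reagents that add atoms: none
Why: Shapiro reaction, in which deprotonation at N–H and at the α′-CH2, loss of sulfinate and N2 and protonation of the vinyllithium place the new alkene next to the former carbonyl carbon and in conjugation with the methyl-bearing alkene, with no stereochemical issue.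

Step 3
Reactants: 5 5-bromo-2-methylpent-2-ene; 6 diethyl oxalate
Product: 8 ethyl 6-methyl-2-oxohept-5-enoate, via Grignard reagent 7 (not isolated)
Conditions: Mg, THF, rt; then added to 6 (2 equiv), THF, −78 °C; 1 M HCl
Reagents that add atoms: none
Why: Grignard acylation with excess oxalate at low temperature should stop at the 2-oxo ester because the magnesium hemiketal persists until the acidic quench; no stereocentre is formed.

Step 4
Reactants: 4 1-methylcyclohexa-1,3-diene; 8 ethyl 6-methyl-2-oxohept-5-enoate
Product: 9 ethyl (1S,3R,4R)-1-methyl-3-(4-methylpent-3-en-1-yl)-2-oxabicyclo[2.2.2]oct-5-ene-3-carboxylate (ester endo, syn to the C5=C6 bridge)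
Conditions: Cu(OTf)2 (10 mol %), 2,2′-(propane-2,2-diyl)bis[(4R)-4-tert-butyl-4,5-dihydro-1,3-oxazole] (11 mol %), CH2Cl2, rt; 4 in excess (3 equiv)
Reagents that add atoms: none
Why: The 2-oxo ester 8 binds copper through both carbonyl oxygens in a square-planar chelate, and the activated ketone C=O adds across the diene termini of 4 in a concerted, asynchronous [4+2] cycloaddition (oxo-Diels–Alder), the reaction class known for glyoxylates and 2-oxo esters with cyclohexa-1,3-diene under copper bis(oxazoline) catalysis. The one new ring, the 2-oxa bridge of the bicyclo[2.2.2]octene, closes by cycloaddition, with C6–C1′ formed at the unsubstituted diene terminus and O–C4′ at the methyl-bearing one. This regiochemistry follows diene polarisation: the methyl group makes the remote terminus the most nucleophilic carbon and lets its own carbon carry the developing positive charge that oxygen quenches. C6 is set by the ligand, whose tert-butyl groups should block the si face of the chelated ketone so that the diene adds to the re face; C1′ is set relative to C6 by endo placement of the copper-bound ester over the diene π system, which leaves the homoprenyl chain exo above the ethano bridge; C4′ follows from suprafacial addition and is erased later. The side-chain alkene of 8 cannot reach its own ketone in an ene geometry across a two-carbon tether, and excess diene disfavours intermolecular ene addition. The step thus needs regio-, endo- and facial selectivity at once, secured by the diene methyl group, the chelated ester and the ligand respectively.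

Step 5
Reactants: 9 ethyl (1S,3R,4R)-1-methyl-3-(4-methylpent-3-en-1-yl)-2-oxabicyclo[2.2.2]oct-5-ene-3-carboxylate
Product: 10 [(1S,3R,4R)-1-methyl-3-(4-methylpent-3-en-1-yl)-2-oxabicyclo[2.2.2]oct-5-en-3-yl]methanol
Conditions: LiAlH4, THF, 0 °C
Reagents that add atoms: none
Why: Hydride reduction of the ester gives the primary alcohol without touching the alkenes, the bridged ether or the three stereocentres.

Step 6
Reactants: 10 [(1S,3R,4R)-1-methyl-3-(4-methylpent-3-en-1-yl)-2-oxabicyclo[2.2.2]oct-5-en-3-yl]methanol
Product: 11 (2R)-6-methyl-2-[(1R)-4-methylcyclohex-3-en-1-yl]hept-5-ene-1,2-diol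
Conditions: Li (excess), EtNH2/THF, −78 °C; then solid NH4Cl
Reagents that add atoms: none
Why: Dissolving-metal reduction (Birch/Benkeser type) cleaves the tertiary allylic C4′–O bond to an alkoxide and an allyl anion that should be protonated at its less substituted terminus C6′, so the alkene settles at C4′=C5′, the C4′ stereocentre is erased and C6 and C1′ are untouched.

Step 7
Reactants: 11 (2R)-6-methyl-2-[(1R)-4-methylcyclohex-3-en-1-yl]hept-5-ene-1,2-diol
Product: 12 (2R)-2-hydroxy-6-methyl-2-[(1R)-4-methylcyclohex-3-en-1-yl]hept-5-en-1-yl 4-methylbenzenesulfonate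
Conditions: TsCl (1.1 equiv), pyridine, cat. DMAP, CH2Cl2, 0 °C to rt
Reagents that add atoms: 4-methylbenzenesulfonyl chloride, Cc1ccc(cc1)S(Cl)(=O)=O
Why: Selective sulfonylation of a 1,2-diol, in which the primary hydroxyl reacts and the tertiary one is sterically excluded; no stereocentre is affected.

Step 8
Reactants: 12 (2R)-2-hydroxy-6-methyl-2-[(1R)-4-methylcyclohex-3-en-1-yl]hept-5-en-1-yl 4-methylbenzenesulfonate
Product: 14 (2R)-6-methyl-2-[(1R)-4-methylcyclohex-3-en-1-yl]hept-5-en-2-ol, the (R,R)-enantiomer of α-bisabolol, via terminal epoxide 13 (not isolated)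
Conditions: LiEt3BH (3 equiv), THF, 0 °C to rt; then H2O
Reagents that add atoms: none
Why: Hydride deprotonates the tertiary alcohol, the alkoxide closes the terminal epoxide by displacing tosylate, and LiEt3BH opens it at the unhindered CH2 (tosylate/epoxide reduction), so C6 keeps its configuration and gains its methyl group.

Step 9
Reactants: 14 (2R)-6-methyl-2-[(1R)-4-methylcyclohex-3-en-1-yl]hept-5-en-2-ol
Product: 15 (3S,6R)-3-bromo-2,2,6-trimethyl-6-[(1R)-4-methylcyclohex-3-en-1-yl]oxane
Conditions: TBCO (1.05 equiv), CH2Cl2, −20 to 0 °C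
Reagents that add atoms: 2,4,4,6-tetrabromocyclohexa-2,5-dien-1-one (TBCO), O=C1C(Br)=CC(Br)(Br)C=C1Br
Why: Bromoetherification, in which Br+ passes from TBCO to the side-chain alkene and the tertiary hydroxyl closes the six-membered ring at the more substituted carbon C2 through a chair with Br equatorial and anti to oxygen and with the C6 methyl, not ring B, in the axial site facing the axial C2 methyl, which sets C3 as S, while a bromonium ion on the ring alkene can be trapped only through a boat and is expected to hand its bromine back.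

Step 10
Reactants: 15 (3S,6R)-3-bromo-2,2,6-trimethyl-6-[(1R)-4-methylcyclohex-3-en-1-yl]oxane
Product: 17 (3S,6R)-3-bromo-2,2,6-trimethyl-6-[(1R,3R,6S)-6-methyl-7-oxabicyclo[4.1.0]heptan-3-yl]oxane, via bromohydrin 16 (not isolated)
Conditions: NBS (1.1 equiv), acetone–H2O (4:1), 0 °C; then 2 M NaOH, rt
Reagents that add atoms: water, O
Why: Bromohydrin formation then base-induced epoxide closure, in which water opens the ring bromonium ion at the tertiary C4′ in the trans-diaxial sense (the C1′ substituent anchors the chair) to put OH at C4′ cis and Br at C5′ trans to that substituent, and the alkoxide then displaces bromide from the rear so that the epoxide oxygen ends on the face of the C1′ substituent.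

Step 11
Reactants: 17 (3S,6R)-3-bromo-2,2,6-trimethyl-6-[(1R,3R,6S)-6-methyl-7-oxabicyclo[4.1.0]heptan-3-yl]oxane
Product: 18 (1S,2S,4R)-4-[(2R,5S)-5-bromo-2,6,6-trimethyloxan-2-yl]-2-chloro-1-methylcyclohexan-1-ol
Conditions: LiCl (5 equiv), AcOH (3 equiv), THF, rt to 40 °C
Reagents that add atoms: lithium chloride, [Li+].[Cl-]
Why: Nucleophilic epoxide opening under weak acid, in which chloride attacks the secondary C5′ with inversion along the trans-diaxial trajectory (for this epoxide diastereomer also the less substituted carbon), giving axial Cl at C5′ and axial tertiary OH at C4′.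

Step 12
Reactants: 18 (1S,2S,4R)-4-[(2R,5S)-5-bromo-2,6,6-trimethyloxan-2-yl]-2-chloro-1-methylcyclohexan-1-ol
Product: 19 (3S,6R)-3-bromo-6-[(1R,3S,4S)-4-bromo-3-chloro-4-methylcyclohexyl]-2,2,6-trimethyloxane
Conditions: TMSBr (1.5 equiv), CH2Cl2, 0 °C
Reagents that add atoms: bromotrimethylsilane, C[Si](C)(C)Br
Why: Conversion of a tertiary alcohol into the bromide, in which ionisation at C4′ is assisted by the antiperiplanar C5′ chlorine and bromide opens the chloronium ion at the tertiary carbon from the face the oxygen left, giving the trans-diaxial bromochloride with overall retention at C4′.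

Step 13
Reactants: 19 (3S,6R)-3-bromo-6-[(1R,3S,4S)-4-bromo-3-chloro-4-methylcyclohexyl]-2,2,6-trimethyloxane
Product: 20 deoxycaespitol, (3S,6R)-3-bromo-6-[(1R,3R,4R)-3-bromo-4-chloro-4-methylcyclohexyl]-2,2,6-trimethyloxane
Conditions: MeCN, 80 °C, sealed tube, dark
Reagents that add atoms: none
Why: Diaxial-to-diequatorial rearrangement of a vicinal dihalide (1,2-halogen interchange through a bridged ion pair), in which each halogen moves to the neighbouring carbon on its own face so that Cl arrives at C4′ and Br at C5′, both equatorial and still trans, the isomer with the tertiary C–Cl bond being expected to be favoured in a polar medium.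

**Compound list**

1 | 3-methylcyclohex-2-en-1-one | CC1=CC(=O)CCC1 | starting material
2 | 4-methyl-N′-(3-methylcyclohex-2-en-1-ylidene)benzenesulfonohydrazide | CC1=CC(=NNS(=O)(=O)c2ccc(C)cc2)CCC1 | intermediate
3 | (5-methylcyclohexa-1,5-dien-1-yl)lithium | [Li]C1=CCCC(C)=C1 | intermediate (not isolated)
4 | 1-methylcyclohexa-1,3-diene | CC1=CC=CCC1 | intermediate
5 | 5-bromo-2-methylpent-2-ene | CC(C)=CCCBr | starting material
6 | diethyl oxalate | CCOC(=O)C(=O)OCC | starting material
7 | (4-methylpent-3-en-1-yl)magnesium bromide | CC(C)=CCC[Mg]Br | intermediate (not isolated)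
8 | ethyl 6-methyl-2-oxohept-5-enoate | CCOC(=O)C(=O)CCC=C(C)C | intermediate
9 | ethyl (1S,3R,4R)-1-methyl-3-(4-methylpent-3-en-1-yl)-2-oxabicyclo[2.2.2]oct-5-ene-3-carboxylate | O1[C@@](C(=O)OCC)([C@@H]2CC[C@@]1(C)C=C2)CCC=C(C)C | intermediate
10 | [(1S,3R,4R)-1-methyl-3-(4-methylpent-3-en-1-yl)-2-oxabicyclo[2.2.2]oct-5-en-3-yl]methanol | O1[C@@](CO)([C@@H]2CC[C@@]1(C)C=C2)CCC=C(C)C | intermediate
11 | (2R)-6-methyl-2-[(1R)-4-methylcyclohex-3-en-1-yl]hept-5-ene-1,2-diol | O[C@@](CO)([C@@H]2CCC(C)=CC2)CCC=C(C)C | intermediate
12 | (2R)-2-hydroxy-6-methyl-2-[(1R)-4-methylcyclohex-3-en-1-yl]hept-5-en-1-yl 4-methylbenzenesulfonate | O[C@@](COS(=O)(=O)c1ccc(C)cc1)([C@@H]2CCC(C)=CC2)CCC=C(C)C | intermediate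
13 | (2R)-2-[(1R)-4-methylcyclohex-3-en-1-yl]-2-(4-methylpent-3-en-1-yl)oxirane | C1O[C@@]1([C@@H]2CCC(C)=CC2)CCC=C(C)C | intermediate (not isolated)
14 | (2R)-6-methyl-2-[(1R)-4-methylcyclohex-3-en-1-yl]hept-5-en-2-ol | O[C@@](C)([C@@H]2CCC(C)=CC2)CCC=C(C)C | intermediate
15 | (3S,6R)-3-bromo-2,2,6-trimethyl-6-[(1R)-4-methylcyclohex-3-en-1-yl]oxane | CC1(C)O[C@@](C)([C@@H]2CCC(C)=CC2)CC[C@@H]1Br | intermediate
16 | (1S,2S,4R)-2-bromo-4-[(2R,5S)-5-bromo-2,6,6-trimethyloxan-2-yl]-1-methylcyclohexan-1-ol | CC1(C)O[C@@](C)([C@@H]2CC[C@](C)(O)[C@@H](Br)C2)CC[C@@H]1Br | intermediate (not isolated)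
17 | (3S,6R)-3-bromo-2,2,6-trimethyl-6-[(1R,3R,6S)-6-methyl-7-oxabicyclo[4.1.0]heptan-3-yl]oxane | CC1(C)O[C@@](C)([C@@H]2CC[C@]3(C)O[C@@H]3C2)CC[C@@H]1Br | intermediate
18 | (1S,2S,4R)-4-[(2R,5S)-5-bromo-2,6,6-trimethyloxan-2-yl]-2-chloro-1-methylcyclohexan-1-ol | CC1(C)O[C@@](C)([C@@H]2CC[C@](C)(O)[C@@H](Cl)C2)CC[C@@H]1Br | intermediate
19 | (3S,6R)-3-bromo-6-[(1R,3S,4S)-4-bromo-3-chloro-4-methylcyclohexyl]-2,2,6-trimethyloxane | CC1(C)O[C@@](C)([C@@H]2CC[C@](C)(Br)[C@@H](Cl)C2)CC[C@@H]1Br | intermediate
20 | deoxycaespitol, (3S,6R)-3-bromo-6-[(1R,3R,4R)-3-bromo-4-chloro-4-methylcyclohexyl]-2,2,6-trimethyloxane | CC1(C)O[C@@](C)([C@@H]2CC[C@@](C)(Cl)[C@H](Br)C2)CC[C@@H]1Br | target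

**Count**

Total steps: 13. Longest linear sequence: 12 steps (steps 1, 2 and 4 to 13, from 3-methylcyclohex-2-en-1-one).

**Steps most likely to fail**

Step 4. The diene methyl group lies next to the copper-bound oxygen in the transition state. Enantiofacial discrimination of the ketone and the ester-endo preference may therefore erode, and ene-type addition of the ketone to an alkene may compete. The fallback sets out from 4 and 8 and returns at 9. The cycloaddition is run with an achiral complex, Cu(OTf)2 with 2,2′-bipyridine, in CH2Cl2, which should give the racemic ester-endo adduct, that is 9 together with its mirror image, ethyl (1R,3S,4S)-1-methyl-3-(4-methylpent-3-en-1-yl)-2-oxabicyclo[2.2.2]oct-5-ene-3-carboxylate F1. The enantiomers are separated by preparative chromatography on a chiral stationary phase, and enantiopure 9 re-enters at step 5, so stereocontrol comes from separation instead of from the catalyst.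

Step 9. Three processes may divert the cyclisation: closure of the five-membered ether by attack of the hydroxyl on the secondary alkene carbon, formation of the C3 epimer through the alternative chair, and capture of a ring-alkene bromonium ion by the hydroxyl. The fallback sets out from 14 and returns at 15, and it separates ring closure from bromination. Hg(OCOCF3)2 in MeCN at 0 °C, followed by aqueous NaBr, should give under reversible oxymercuration the six-membered ether with equatorial mercury, bromo{(3S,6R)-2,2,6-trimethyl-6-[(1R)-4-methylcyclohex-3-en-1-yl]oxan-3-yl}mercury F2. Brominolysis with Br2 and LiBr in pyridine under O2 replaces mercury by bromine with retention and in the same operation adds bromine to the ring alkene, giving (3S,6R)-3-bromo-6-[(1R,3S,4S)-3,4-dibromo-4-methylcyclohexyl]-2,2,6-trimethyloxane F3. NaI in acetone then removes only the vicinal dibromide by anti elimination and returns 15.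

Step 13. The halogen interchange may stop at an unfavourable equilibrium, or HBr may be lost from the tertiary bromide on heating. The fallback sets out from 15 and returns at 20 under kinetic control. mCPBA (CH2Cl2, NaHCO3) epoxidises the ring alkene on both faces; the diastereomer with oxygen cis to the C1′ substituent is 17 and is used as before. The other, (3S,6R)-3-bromo-2,2,6-trimethyl-6-[(1S,3R,6R)-6-methyl-7-oxabicyclo[4.1.0]heptan-3-yl]oxane F4, is opened by HBr (48 % aq., CHCl3, 0 °C) in the trans-diaxial sense at the tertiary carbon to give (1S,2S,5R)-2-bromo-5-[(2R,5S)-5-bromo-2,6,6-trimethyloxan-2-yl]-2-methylcyclohexan-1-ol F5. SOCl2 and pyridine (CH2Cl2, −20 °C) turn the axial hydroxyl into a chlorosulfite that leaves with the help of the antiperiplanar bromine. Chloride should open the resulting bromonium ion at the tertiary C4′, which places Cl at C4′ and leaves Br at C5′ on the face of the C1′ substituent, giving 20 directly.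

**Further compounds**

F1 | step 4 | ethyl (1R,3S,4S)-1-methyl-3-(4-methylpent-3-en-1-yl)-2-oxabicyclo[2.2.2]oct-5-ene-3-carboxylate | O1[C@](C(=O)OCC)([C@H]2CC[C@]1(C)C=C2)CCC=C(C)C
F2 | step 9 | bromo{(3S,6R)-2,2,6-trimethyl-6-[(1R)-4-methylcyclohex-3-en-1-yl]oxan-3-yl}mercury | CC1(C)O[C@@](C)([C@@H]2CCC(C)=CC2)CC[C@@H]1[Hg]Br
F3 | step 9 | (3S,6R)-3-bromo-6-[(1R,3S,4S)-3,4-dibromo-4-methylcyclohexyl]-2,2,6-trimethyloxane | CC1(C)O[C@@](C)([C@@H]2CC[C@](C)(Br)[C@@H](Br)C2)CC[C@@H]1Br
F4 | step 13 | (3S,6R)-3-bromo-2,2,6-trimethyl-6-[(1S,3R,6R)-6-methyl-7-oxabicyclo[4.1.0]heptan-3-yl]oxane | CC1(C)O[C@@](C)([C@@H]2CC[C@@]3(C)O[C@H]3C2)CC[C@@H]1Br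
F5 | step 13 | (1S,2S,5R)-2-bromo-5-[(2R,5S)-5-bromo-2,6,6-trimethyloxan-2-yl]-2-methylcyclohexan-1-ol | CC1(C)O[C@@](C)([C@@H]2CC[C@](C)(Br)[C@@H](O)C2)CC[C@@H]1Br
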